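Readings and results come from a simulation for substances that don't exist.

The bench decision for flask larch is whether to wait, heat or recharge, so the examination starts with what has stopped it.

| setting | larch | cedar | flask |
|---|---|---|---|
| starting material | 10 mM | 10 mM | 10 mM |
| second substrate | 2 equiv | 4 equiv | 2.00 equiv |
| coupling partner | 3 equiv | 3 equiv | 3.00 equiv |
| capture agent | 10 mM | 10 mM | 10.0 mM |
| free catalyst | 20 mol% | 20 mol% | 20 mol% |
| temperature | 70 °C | 76 °C | 70 °C |
| remark | the very flask that is asked about, followed so far | run made earlier |  |
| time |  |  | 5.0 min |

| run | time / min | target / % | starting material / % |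
|---|---|---|---|
| larch | 0.333 | 4.3 | 94.0 |
| larch | 0.667 | 9.2 | 90.3 |
| larch | 1.00 | 11.1 | 85.3 |
| larch | 2.00 | 18.3 | 81.6 |
| larch | 4.00 | 19.3 | 77.6 |
| cedar | 0.417 | 5.5 | 94.0 |
| cedar | 0.833 | 8.1 | 92.5 |
| cedar | 1.33 | 9.9 | 88.0 |
| cedar | 2.50 | 11.8 | 87.6 |
| cedar | 5.00 | 11.5 | 85.9 |

(readings scatter by 1 percentage point)

- target taken out counts as made
- reactions considered so far: starting material + free catalyst <-> catalyst intermediate A; coupling partner + catalyst intermediate A -> free catalyst + target; second substrate + free catalyst <-> catalyst intermediate B; coupling partner + catalyst intermediate B -> free catalyst + second product; catalyst intermediate B + capture agent -> trapped intermediate; target <-> isomer of the product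
- additions bring no volume worth counting

- Tuesday's: at 5.0 min add free catalyst, 100% of the amount charged, then wait 5.0 min
- Sunday's: change nothing and wait 5.0 min more
- Friday's: at 5.0 min raise the temperature by 10 K, then wait 5.0 min
- Thursday's: at 5.0 min take out 90% of the target then present, then wait 5.0 min
- Saturday's: at 5.0 min add coupling partner, 100% of the amount charged, then wait 5.0 min

- target, in percent of the starting material first charged, at 5.0 min
- the remedy with the largest gain of target, or "none" below 2 percentage points (Tuesday's / Sunday's / Friday's / Thursday's / Saturday's / none)
- target present, with what was taken out counted in, in percent of the starting material first charged, after Friday's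
- target present, with what was taken out counted in, in percent of the starting material first charged, after Thursday's

**Why has larch stopped?** Between 2.00 min and 4.00 min the target moves from 18.3% to 19.3%, about the scatter of a reading, yet 77.6% of the starting material still stands. So the stall is not for want of starting material. I take the catalyst to be lost to the capture agent, charged at 10.0 mM, more than the 2.00 mM of catalyst.

**What do you carry away?** A reading of 19.3% on a loading of 20 mol% gives 0.965. That is the turnover number on target, the target made per catalyst charged up to the stall.

**How does it move with the recipe?** Free catalyst divides between starting material and second substrate, and catalyst intermediate B divides between coupling partner and capture agent. So at fixed temperature, with the binding steps near balance and the reagents near their charge, I expect it to follow starting material over second substrate, times coupling partner over capture agent.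

**Does cedar bear that out?** Cedar doubles the second substrate, so the rule asks for a factor of 0.500. Its reading gives 0.575, a factor of 0.596. Cedar also ran at 76 °C, so the direction holds and the factor stays loose.

**But fresh catalyst meets the same capture agent?** It does, and I reckon about 8.00 mM of capture agent to remain, more than the new dose. The new dose should therefore earn the same turnover number, and Tuesday's should bring 19 percentage points, above the margin of 2 points. My reckoning is about 19.3% now, with Tuesday's as the remedy.

The forecast says 19.8%, Tuesday's, 19% after Friday's and 20.2% after Thursday's, on the ground that “the reaction has stalled because the catalyst has died”.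

Larch gives 19.5% at 5.0 min. The remedy is Tuesday's, while Friday's ends at 15.4% and Thursday's at 20.2%. At that time trapped intermediate holds 96.3% of the catalyst, with 82.1% of the coupling partner still free. The turnover number of 0.965 prices Tuesday's at 19 points, and it brings 18 points.

    starting material + free catalyst ⇌ catalyst intermediate A (K = 190 /M, k = 6.42 /M/s, Ea = 51.0 kJ/mol, ΔH = −23.0 kJ/mol)
    coupling partner + catalyst intermediate A → free catalyst + target (k = 2.31 /M/s, Ea = 53.0 kJ/mol)
    second substrate + free catalyst ⇌ catalyst intermediate B (K = 180 /M, k = 8.69 /M/s, Ea = 40.0 kJ/mol, ΔH = −32.0 kJ/mol)
    coupling partner + catalyst intermediate B → free catalyst + second product (k = 1.58 /M/s, Ea = 61.0 kJ/mol)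
    catalyst intermediate B + capture agent → trapped intermediate (k = 2.87 /M/s, Ea = 39.0 kJ/mol)
    target ⇌ isomer of the product (K = 1.90, k = 4.72 × 10⁻⁴ /s, Ea = 104 kJ/mol, ΔH = −48.0 kJ/mol)
    (constants at 70 °C)

A neighbouring flask charges 40 mM of starting material on the same equivalents and loading, with capture agent at 10.0 mM. Coupling partner over capture agent is then 4.00 times that of larch, so the rule, which asks for reagents near their charge, puts the turnover number at 3.86 and the target at 77.2%. The computed flask gives 60.0%, a turnover number of 3.00, and there the condition of the rule fails: starting material stands at 33.2%, coupling partner at 35.7% and capture agent at 29.6% of their charges.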